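**Retrosynthetic overview**
1. Aldol condensation of 1 with 2 (through 3 and 4) gives the symmetric allyl donor 5, which carries both aryl rings and the future lactone carbonyl.
2. Key disconnection: the C–C bond between the aryl-bearing and the carboxyl-bearing ring carbons, and the lactone C–O bond. Two equivalents of 5 add to the C2-symmetric dialdehyde made in the flask from L-tartrate 6 (through 7, 8 and 9) and close to bis-lactone 10.
3. The C2 axis runs through the central diol bond: unmasking (11) and glycol cleavage/oxidation (through 12) turn each tartrate carbon into the carboxyl carbon of acid 13.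
4. Ether cleavage (through 14) and esterification give 15.
5. Ring order: the aryl rings are bought; both γ-lactone rings, all four stereocentres and both Z-alkenes form together in step 2; no other ring is made.

Assumption: the SMILES is read as the (2S,3R)-cis lactone with a Z-ylidene (ylidene aryl on the side of the lactone carbonyl).

**Step 1**
Reactants: 1 3,4-dimethoxybenzaldehyde; 2 methyl 3-(3,4-dimethoxyphenyl)propanoate
Product: 5 methyl (2E)-3-(3,4-dimethoxyphenyl)-2-[(3,4-dimethoxyphenyl)methyl]prop-2-enoate, via lithium aldolate 3 (not isolated), via aldol acetate 4 (not isolated)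
Conditions: 2, LiN(i-Pr)2, THF, −78 °C; add 1; Ac2O, −78 → 23 °C; DBU, 23 °C
Reagents that add atoms: none
Why: Directed ester-enolate aldol addition followed by acetylation and DBU-promoted E1cB elimination (aldol condensation) delivers the conjugated ester with the aryl trans to the ester (E) as the thermodynamic product, and no stereocentre is formed.

**Step 2**
Reactants: 5 methyl (2E)-3-(3,4-dimethoxyphenyl)-2-[(3,4-dimethoxyphenyl)methyl]prop-2-enoate (2.2 equiv); 6 dimethyl (4R,5R)-2,2-dimethyl-1,3-dioxolane-4,5-dicarboxylate (dimethyl 2,3-O-isopropylidene-L-tartrate)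
Product: 10 5,5'-[(4S,5S)-2,2-dimethyl-1,3-dioxolane-4,5-diyl]bis{(3Z,4R,5S)-4-(3,4-dimethoxyphenyl)-3-[(3,4-dimethoxyphenyl)methylidene]oxolan-2-one}, via allyltitanium reagent 7 (not isolated), via dialdehyde 8 (not isolated), via open-chain diol diester 9 (not isolated)
Conditions: 5, LiN(i-Pr)2, THF, −78 °C, then ClTi(OiPr)3 (gives 7); 6, i-Bu2AlH (2.05 equiv), PhMe, −78 °C (gives 8), cannulated cold into 7; −78 → 23 °C, 12 h; aq. NH4Cl
Reagents that add atoms: none
Why: Proposed new method: deprotonation of the doubly benzylic-allylic CH2 of 5 gives a 1,3-diarylallyl anion with two identical termini (no regiochemical issue), and its triisopropoxytitanium derivative 7 adds to each formyl group of 8 through a closed Zimmerman–Traxler chair in which the alkene aryl cis to the metal-bearing carbon enforces the 4,5-syn (cis-lactone) relationship, the aryl on the metal-bearing carbon sits equatorial to avoid A(1,3) strain and so ends cis to the ester (Z-ylidene), and Felkin–Anh attack anti to the dioxolane oxygen of the L-tartrate-derived aldehyde fixes 5S and therefore 4R, after which the titanium alkoxides of 9 transesterify onto the adjacent methyl esters to close both γ-lactones at once; the closest known reaction types are the Dreiding–Schmidt 2-(alkoxycarbonyl)allylation–lactonization and allyltitanium additions to α-alkoxy aldehydes.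

**Step 3**
Reactants: 10 5,5'-[(4S,5S)-2,2-dimethyl-1,3-dioxolane-4,5-diyl]bis{(3Z,4R,5S)-4-(3,4-dimethoxyphenyl)-3-[(3,4-dimethoxyphenyl)methylidene]oxolan-2-one}
Product: 11 5,5'-[(1R,2R)-1,2-dihydroxyethane-1,2-diyl]bis{(3Z,4R,5S)-4-(3,4-dimethoxyphenyl)-3-[(3,4-dimethoxyphenyl)methylidene]oxolan-2-one}
Conditions: CF3CO2H/H2O 9:1, 0 → 23 °C
Reagents that add atoms: none
Why: Acid-catalysed acetal hydrolysis removes the isopropylidene group and leaves the lactones, aryl methyl ethers, Z-alkenes and all stereocentres untouched because no base is present.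

**Step 4**
Reactants: 11 5,5'-[(1R,2R)-1,2-dihydroxyethane-1,2-diyl]bis{(3Z,4R,5S)-4-(3,4-dimethoxyphenyl)-3-[(3,4-dimethoxyphenyl)methylidene]oxolan-2-one}
Product: 13 (2S,3R,4Z)-3-(3,4-dimethoxyphenyl)-4-[(3,4-dimethoxyphenyl)methylidene]-5-oxooxolane-2-carboxylic acid (2 equiv per 11), via aldehyde 12 (not isolated)
Conditions: NaIO4, THF/H2O, 0 °C; then NaClO2, NaH2PO4, 2-methyl-2-butene, t-BuOH/H2O, 23 °C
Reagents that add atoms: sodium chlorite, [Na+].[O-]Cl=O
Why: Periodate (Malaprade) glycol cleavage converts each carbinol carbon of the former tartrate unit into the formyl group of 12, and immediate Pinnick (Lindgren–Kraus) oxidation of the hydrated aldehyde at about pH 4 gives the acid faster than the C2 stereocentre can enolize, so configuration is retained and no new stereocentre is formed.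

**Step 5**
Reactants: 13 (2S,3R,4Z)-3-(3,4-dimethoxyphenyl)-4-[(3,4-dimethoxyphenyl)methylidene]-5-oxooxolane-2-carboxylic acid
Product: 15 methyl (2S,3R,4Z)-3-(3,4-dihydroxyphenyl)-4-[(3,4-dihydroxyphenyl)methylidene]-5-oxooxolane-2-carboxylate, via tetrahydroxy acid 14 (not isolated)
Conditions: BBr3 (10 equiv), CH2Cl2, −78 → 0 °C; then MeOH, 0 → 40 °C, under argon
Reagents that add atoms: methanol, CO
Why: Boron tribromide dealkylates the four aryl methyl ethers (Lewis acid-assisted SN2 by bromide at methyl) to give 14, and the HBr released on methanol quench drives Fischer esterification of the carboxylic acid while the γ-lactone, the favoured closed form under acid, and both stereocentres are left intact.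

**Compound list**
1 | 3,4-dimethoxybenzaldehyde | COc1ccc(C=O)cc1OC | starting material
2 | methyl 3-(3,4-dimethoxyphenyl)propanoate | COC(=O)CCc1ccc(OC)c(OC)c1 | starting material
3 | lithium 1,3-bis(3,4-dimethoxyphenyl)-2-(methoxycarbonyl)propan-1-olate (racemic diastereomer mixture) | [Li+].COC(=O)C(Cc1ccc(OC)c(OC)c1)C([O-])c1ccc(OC)c(OC)c1 | intermediate
4 | methyl 3-(acetyloxy)-3-(3,4-dimethoxyphenyl)-2-[(3,4-dimethoxyphenyl)methyl]propanoate (racemic diastereomer mixture) | COC(=O)C(Cc1ccc(OC)c(OC)c1)C(OC(C)=O)c1ccc(OC)c(OC)c1 | intermediate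
5 | methyl (2E)-3-(3,4-dimethoxyphenyl)-2-[(3,4-dimethoxyphenyl)methyl]prop-2-enoate | COC(=O)/C(=C/c1ccc(OC)c(OC)c1)Cc1ccc(OC)c(OC)c1 | intermediate
6 | dimethyl (4R,5R)-2,2-dimethyl-1,3-dioxolane-4,5-dicarboxylate | COC(=O)[C@@H]1OC(C)(C)O[C@H]1C(=O)OC | starting material
7 | tri(propan-2-yloxy)[(2Z)-1,3-bis(3,4-dimethoxyphenyl)-2-(methoxycarbonyl)prop-2-en-1-yl]titanium (racemic at the metal-bearing carbon) | COC(=O)/C(=C/c1ccc(OC)c(OC)c1)C(c1ccc(OC)c(OC)c1)[Ti](OC(C)C)(OC(C)C)OC(C)C | intermediate
8 | (4R,5R)-2,2-dimethyl-1,3-dioxolane-4,5-dicarbaldehyde | O=C[C@@H]1OC(C)(C)O[C@H]1C=O | intermediate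
9 | (4S,5S)-2,2-dimethyl-1,3-dioxolane carrying on C4 and on C5 a (1S,2R,3Z)-1-hydroxy-2,4-bis(3,4-dimethoxyphenyl)-3-(methoxycarbonyl)but-3-en-1-yl arm (present as its titanium alkoxide) | CC1(C)O[C@@H]([C@@H](O)[C@H](c2ccc(OC)c(OC)c2)/C(=C/c2ccc(OC)c(OC)c2)C(=O)OC)[C@@H](O1)[C@@H](O)[C@H](c1ccc(OC)c(OC)c1)/C(=C/c1ccc(OC)c(OC)c1)C(=O)OC | intermediate
10 | 5,5'-[(4S,5S)-2,2-dimethyl-1,3-dioxolane-4,5-diyl]bis{(3Z,4R,5S)-4-(3,4-dimethoxyphenyl)-3-[(3,4-dimethoxyphenyl)methylidene]oxolan-2-one} | CC1(C)O[C@@H]([C@H]2OC(=O)/C(=C\c3ccc(OC)c(OC)c3)[C@H]2c2ccc(OC)c(OC)c2)[C@@H](O1)[C@H]1OC(=O)/C(=C\c2ccc(OC)c(OC)c2)[C@H]1c1ccc(OC)c(OC)c1 | intermediate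
11 | 5,5'-[(1R,2R)-1,2-dihydroxyethane-1,2-diyl]bis{(3Z,4R,5S)-4-(3,4-dimethoxyphenyl)-3-[(3,4-dimethoxyphenyl)methylidene]oxolan-2-one} | O[C@@H]([C@H]1OC(=O)/C(=C\c2ccc(OC)c(OC)c2)[C@H]1c1ccc(OC)c(OC)c1)[C@@H](O)[C@H]1OC(=O)/C(=C\c2ccc(OC)c(OC)c2)[C@H]1c1ccc(OC)c(OC)c1 | intermediate
12 | (2S,3R,4Z)-3-(3,4-dimethoxyphenyl)-4-[(3,4-dimethoxyphenyl)methylidene]-5-oxooxolane-2-carbaldehyde | O=C[C@H]1OC(=O)/C(=C\c2ccc(OC)c(OC)c2)[C@H]1c1ccc(OC)c(OC)c1 | intermediate
13 | (2S,3R,4Z)-3-(3,4-dimethoxyphenyl)-4-[(3,4-dimethoxyphenyl)methylidene]-5-oxooxolane-2-carboxylic acid | OC(=O)[C@H]1OC(=O)/C(=C\c2ccc(OC)c(OC)c2)[C@H]1c1ccc(OC)c(OC)c1 | intermediate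
14 | (2S,3R,4Z)-3-(3,4-dihydroxyphenyl)-4-[(3,4-dihydroxyphenyl)methylidene]-5-oxooxolane-2-carboxylic acid | OC(=O)[C@H]1OC(=O)/C(=C\c2ccc(O)c(O)c2)[C@H]1c1ccc(O)c(O)c1 | intermediate
15 | methyl (2S,3R,4Z)-3-(3,4-dihydroxyphenyl)-4-[(3,4-dihydroxyphenyl)methylidene]-5-oxooxolane-2-carboxylate | COC(=O)[C@H]1OC(=O)/C(=C\c2ccc(O)c(O)c2)[C@H]1c1ccc(O)c(O)c1 | target

**Total step count:** 5
**Longest linear sequence:** 5 steps (2 → 5 → 10 → 11 → 13 → 15)

**Steps most likely to fail**

Step 2. The risks are incomplete deprotonation or Michael self-addition of the allyl anion, sluggish release of the dialdehyde from its aluminium hemiacetal, imperfect double diastereocontrol over two additions, and base-induced drift of the exocyclic alkene into the ring. The fallback sets out from 5 and 6 and comes back at 10. Compound 5 is deprotonated as before and quenched with BrCCl2CCl2Br to give the allylic bromide methyl (2Z)-2-[bromo(3,4-dimethoxyphenyl)methyl]-3-(3,4-dimethoxyphenyl)prop-2-enoate F1. Separately, 6 is reduced with i-Bu2AlH and dialdehyde 8 is isolated crude. F1 and 8 are then joined in a Barbier reaction with In powder in THF at 23 °C, which goes through the same chair transition state without strong base and gives 9. Catalytic TsOH in CH2Cl2 closes 9 to 10.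

Step 4. The risks are epimerization of aldehyde 12 at C2 towards the trans lactone and chlorination of the electron-rich aryl rings by hypochlorite. The fallback sets out from 11 and comes back at 15. Compound 11 is cleaved with NaIO4 as before and 12 is extracted into CH2Cl2. It is then oxidized in methanol with KHSO5 (used as 2KHSO5·KHSO4·K2SO4), which converts the methyl hemiacetal directly into the ester methyl (2S,3R,4Z)-3-(3,4-dimethoxyphenyl)-4-[(3,4-dimethoxyphenyl)methylidene]-5-oxooxolane-2-carboxylate F2 without chlorine-based oxidants. The four methyl ethers of F2 are cleaved with BBr3 (CH2Cl2, −78 → −20 °C, aqueous work-up), which gives 15 without a separate esterification.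

Step 5. The risks are lactone opening by BBr3/HBr, incomplete esterification, and air oxidation of the free catechols during purification. The fallback sets out from 13 and comes back at 15. Compound 13 is demethylated with BBr3 and worked up with water to give 14, which is not purified but peracetylated (Ac2O, pyridine, aqueous work-up) to (2S,3R,4Z)-3-[3,4-bis(acetyloxy)phenyl]-4-{[3,4-bis(acetyloxy)phenyl]methylidene}-5-oxooxolane-2-carboxylic acid F3. F3 is air-stable and can be purified on silica. HCl in MeOH (from AcCl, 23 → 40 °C) then removes the four aryl acetates by methanolysis and esterifies the acid in the same operation to give 15.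

**Further compounds**
F1 | step 2 | methyl (2Z)-2-[bromo(3,4-dimethoxyphenyl)methyl]-3-(3,4-dimethoxyphenyl)prop-2-enoate (racemic) | COC(=O)/C(=C/c1ccc(OC)c(OC)c1)C(Br)c1ccc(OC)c(OC)c1
F2 | step 4 | methyl (2S,3R,4Z)-3-(3,4-dimethoxyphenyl)-4-[(3,4-dimethoxyphenyl)methylidene]-5-oxooxolane-2-carboxylate | COC(=O)[C@H]1OC(=O)/C(=C\c2ccc(OC)c(OC)c2)[C@H]1c1ccc(OC)c(OC)c1
F3 | step 5 | (2S,3R,4Z)-3-[3,4-bis(acetyloxy)phenyl]-4-{[3,4-bis(acetyloxy)phenyl]methylidene}-5-oxooxolane-2-carboxylic acid | OC(=O)[C@H]1OC(=O)/C(=C\c2ccc(OC(C)=O)c(OC(C)=O)c2)[C@H]1c1ccc(OC(C)=O)c(OC(C)=O)c1
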